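**Retrosynthetic overview**

- Feature: the chain C9'–C8'–C8–C9, with benzylic C7' on C8' and benzylic C7 on C8, is a trans-α,β-disubstituted γ-butyrolactone in disguise (C9' = lactone carbonyl, C9 = acetal carbon). The 8S,8'S bridgehead pair of the cis-fused dioxabicyclo[3.3.0]octane corresponds to the trans lactone.
- Last events: fluoride release of the Ar1 phenol, after a one-flask double SN1 etherification of an acyclic tetraol. This closes ring 2 (C7'–O–C9–C8–C8') and then ring 1 (C7–O–C9'–C8'–C8); no ring of the target exists earlier.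
- The tetraol comes from exhaustive hydride reduction of a 3-(aryl-hydroxymethyl)-4-aroyl-5-menthyloxy lactone, itself the unmasked form of a dithiane adduct.
- Key disconnection: C7–C8 and C7'–C8' in one three-component operation, from lithiated Ar1-dithiane, the (5S)-menthyloxybutenolide and O-prenylvanillin.
- The components come from furfural and (+)-menthol, from vanillin and propane-1,3-dithiol, and from vanillin and prenyl bromide.

Key step: step 6

Remark on the chemistry: the carbinol centres C7' (from the aldol) and C7 (from the hydride reduction) are both ionised and re-formed in step 9. The (7'R) aldol epimer is therefore drawn for 15–17, its C7' epimer (if formed) is carried along to the same furofuran, and C7 of 17 and 18 is left undefined.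

**Step 1**
Reactants: 1 furfural
Product: 3 5-hydroxyfuran-2(5H)-one (racemic hemiacetal), via furfural endoperoxide 2 (not isolated)
Conditions: O2, hν (visible), methylene blue (cat.), MeOH, rt
Reagents that add atoms: dioxygen, O=O
Why: Dye-sensitised singlet-oxygen [4+2] cycloaddition across C2/C5 of the furan gives endoperoxide 2, which methanol fragments with loss of the formyl carbon as methyl formate (photo-oxygenation of furfural); the hemiacetal carbon equilibrates, so no stereocentre needs control.

**Step 2**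
Reactants: 3 5-hydroxyfuran-2(5H)-one; 4 (+)-menthol
Product: 6 (5S)-5-[(1S,2R,5S)-menthyloxy]furan-2(5H)-one, via (5R)-epimeric acetal 5 (not isolated)
Conditions: p-TsOH·H2O (cat.), toluene, reflux, Dean–Stark; crystallisation from hexane, mother liquor re-equilibrated with the acid and recrystallised
Reagents that add atoms: none
Why: Acid-catalysed acetalisation gives both C5 epimers, which interconvert through the cyclic oxocarbenium ion, so the acetal centre is set by crystallisation-induced diastereomer transformation, the (5S) acetal of (+)-menthol being the mirror image of the well-known crystalline (5R) acetal of (−)-menthol.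

**Step 3**
Reactants: 7 vanillin; 8 propane-1,3-dithiol
Product: 9 4-(1,3-dithian-2-yl)-2-methoxyphenol
Conditions: BF3·OEt2 (cat.), CH2Cl2, 0 °C → rt
Reagents that add atoms: none
Why: Lewis-acid-catalysed dithioacetalisation of an aromatic aldehyde, which the free phenol tolerates; doing this before silylation keeps the silyl ether away from the Lewis acid.

**Step 4**
Reactants: 9 4-(1,3-dithian-2-yl)-2-methoxyphenol
Product: 10 2-[3-methoxy-4-(triisopropylsilyloxy)phenyl]-1,3-dithiane
Conditions: TIPSCl, imidazole, DMF, rt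
Reagents that add atoms: triisopropylsilyl chloride, CC(C)[Si](Cl)(C(C)C)C(C)C
Why: Imidazole-promoted O-silylation of the phenol gives a bulky aryl silyl ether that should withstand n-BuLi at low temperature, hydride and mild acid, and is removable by fluoride without touching the prenyl ether.

**Step 5**
Reactants: 7 vanillin
Product: 11 3-methoxy-4-(3-methylbut-2-enyloxy)benzaldehyde
Conditions: prenyl bromide, K2CO3, DMF, rt
Reagents that add atoms: prenyl bromide, CC(C)=CCBr
Why: Williamson ether synthesis, SN2 attack of the phenoxide on the primary allylic bromide.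

**Step 6**
Reactants: 10 2-[3-methoxy-4-(triisopropylsilyloxy)phenyl]-1,3-dithiane; 6 (5S)-5-[(1S,2R,5S)-menthyloxy]furan-2(5H)-one; 11 3-methoxy-4-(3-methylbut-2-enyloxy)benzaldehyde
Product: 15 (3R,4S,5S)-3-[(R)-aryl(hydroxy)methyl]-4-(2-aryl-1,3-dithian-2-yl)-5-menthyloxydihydrofuran-2(3H)-one, via 2-lithio-1,3-dithiane 12 (not isolated), via lithium lactone enolate 13 (not isolated), via lithium aldolate 14 (not isolated)
Conditions: n-BuLi, THF, −78 → −20 °C; 6, −78 °C; 11, −78 °C; AcOH, −78 °C
Reagents that add atoms: none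
Why: n-BuLi removes the C2 proton of 10 to give the sulfur-stabilised carbanion 12, which adds in a conjugate sense to C8 (C4 of the furanone) of 6; the lithium enolate 13 is then intercepted at C8' by aldehyde 11 to give aldolate 14, protonated cold by AcOH. The closest known reaction type is the tandem conjugate addition–aldol of lithiated 2-aryl-1,3-dithianes on 5-alkoxyfuran-2(5H)-ones, so this is known chemistry with new aryl partners. No ring is closed; C7–C8 and C7'–C8' are formed on the existing lactone. C8 is controlled by the C9 acetal centre, the nucleophile entering anti to the menthyloxy group (8S); C8' is controlled by the bulky dithianyl group now on C8, the aldehyde entering anti to it (trans,trans lactone, the arrangement that becomes 8'S). C7' is set only by the aldehyde orientation in the aldol transition state, a pair of carbinol epimers is to be expected, and the centre is not relied on because step 9 ionises it. The step needs 1,4- over 1,2-addition and irreversible enolate capture: the soft, hindered dithianyl anion and the unhindered β-carbon of the γ-alkoxybutenolide favour conjugate addition, and holding the aldol at −78 °C with an acidic quench suppresses retro-aldol equilibration.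

**Step 7**
Reactants: 15 dithiane aldol adduct
Product: 16 (3R,4S,5S)-3-[(R)-aryl(hydroxy)methyl]-4-[3-methoxy-4-(triisopropylsilyloxy)benzoyl]-5-menthyloxydihydrofuran-2(3H)-one
Conditions: MeI, CaCO3, MeCN–H2O (9:1), 45 °C
Reagents that add atoms: water, O
Why: Alkylative dithioacetal hydrolysis (S-methylation, aryl-stabilised thionium ion, capture by water) is non-oxidative and free of thiophilic divalent mercury salts, so the prenyl alkene and the free carbinol are spared, while CaCO3 scavenges HI to protect the menthyl acetal and silyl ether; C8, now α to the ketone, stays in the favoured trans,trans arrangement.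

**Step 8**
Reactants: 16 keto lactone
Product: 17 (1R,2S,3S)-2,3-bis(hydroxymethyl)-1-(3-methoxy-4-prenyloxyphenyl)-4-(3-methoxy-4-triisopropylsilyloxyphenyl)butane-1,4-diol (C4 = C7 epimer mixture)
Conditions: LiAlH4, THF, 0 °C → rt; H2O, 15% aq. NaOH, H2O
Reagents that add atoms: none
Why: LiAlH4 reduces the aryl ketone and the lactone, and the ring-opened hemiacetal at C9 collapses to an aldehyde that is reduced as well, releasing menthol; the new C7 carbinol forms without control, which is harmless because it is ionised in step 9, and C8/C8' are not touched.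

**Step 9**
Reactants: 17 tetraol
Product: 19 O-triisopropylsilyl ether of the target furofuran, via monocyclic tetrahydrofuran diol 18 (not isolated)
Conditions: CSA (10 mol%), CH2Cl2, 4 Å molecular sieves, 0 °C → rt
Reagents that add atoms: none
Why: Acid-catalysed dehydrative etherification of 1,4-diaryl-2,3-bis(hydroxymethyl)butane-1,4-diols: each para-oxygenated benzylic carbinol ionises to a quinone-methide-like cation that the 1,4-related primary hydroxyl captures in a 5-exo-trig closure (C7' first, being alkoxy-stabilised, then C7), and in each kinetic capture the aryl group takes the exo position trans to the neighbouring ring substituent whatever the carbinol configuration was, giving 7R and 7'R on the cis-fused core fixed by 8S,8'S.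

**Step 10**
Reactants: 19 silyl-protected furofuran
Product: 20 target, 4-[(1R,3aS,4R,6aS)-4-[3-methoxy-4-(3-methylbut-2-enyloxy)phenyl]tetrahydro-1H,3H-furo[3,4-c]furan-1-yl]-2-methoxyphenol
Conditions: TBAF, AcOH, THF, 0 °C
Reagents that add atoms: none
Why: Fluoride cleavage of the aryl silyl ether, buffered with AcOH so that no free phenoxide para to the C7 benzylic ether persists; the prenyl ether and the furofuran are inert and no stereocentre is touched.

**Compound list**

1 | furfural | O=Cc1ccco1 | starting material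
2 | furfural 2,5-endoperoxide, 2,3,7-trioxabicyclo[2.2.1]hept-5-ene-1-carbaldehyde (racemic) | O=CC12C=CC(OO1)O2 | intermediate
3 | 5-hydroxyfuran-2(5H)-one (racemic) | O=C1C=CC(O)O1 | intermediate
4 | (+)-menthol, (1S,2R,5S)-2-isopropyl-5-methylcyclohexanol | CC(C)[C@H]1CC[C@H](C)C[C@@H]1O | starting material
5 | (5R)-5-[(1S,2R,5S)-menthyloxy]furan-2(5H)-one (equilibrating epimer) | O=C1C=C[C@H](O[C@H]2C[C@@H](C)CC[C@@H]2C(C)C)O1 | intermediate
6 | (5S)-5-[(1S,2R,5S)-menthyloxy]furan-2(5H)-one | O=C1C=C[C@@H](O[C@H]2C[C@@H](C)CC[C@@H]2C(C)C)O1 | intermediate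
7 | vanillin | COc1cc(C=O)ccc1O | starting material
8 | propane-1,3-dithiol | SCCCS | starting material
9 | 4-(1,3-dithian-2-yl)-2-methoxyphenol | COc1cc(C2SCCCS2)ccc1O | intermediate
10 | 2-[3-methoxy-4-(triisopropylsilyloxy)phenyl]-1,3-dithiane | COc1cc(C2SCCCS2)ccc1O[Si](C(C)C)(C(C)C)C(C)C | intermediate
11 | 3-methoxy-4-(3-methylbut-2-enyloxy)benzaldehyde | COc1cc(C=O)ccc1OCC=C(C)C | intermediate
12 | 2-lithio-2-[3-methoxy-4-(triisopropylsilyloxy)phenyl]-1,3-dithiane | COc1cc(C2([Li])SCCCS2)ccc1O[Si](C(C)C)(C(C)C)C(C)C | intermediate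
13 | lithium enolate of (4S,5S)-4-(2-aryl-1,3-dithian-2-yl)-5-menthyloxydihydrofuran-2(3H)-one | [Li]OC1=C[C@H](C2(c3ccc(O[Si](C(C)C)(C(C)C)C(C)C)c(OC)c3)SCCCS2)[C@@H](O[C@H]2C[C@@H](C)CC[C@@H]2C(C)C)O1 | intermediate
14 | lithium alkoxide (aldolate) of 15 | O=C1[C@@H]([C@@H](O[Li])c2ccc(OCC=C(C)C)c(OC)c2)[C@H](C2(c3ccc(O[Si](C(C)C)(C(C)C)C(C)C)c(OC)c3)SCCCS2)[C@@H](O[C@H]2C[C@@H](C)CC[C@@H]2C(C)C)O1 | intermediate
15 | (3R,4S,5S)-3-[(R)-hydroxy{3-methoxy-4-(3-methylbut-2-enyloxy)phenyl}methyl]-4-{2-[3-methoxy-4-(triisopropylsilyloxy)phenyl]-1,3-dithian-2-yl}-5-[(1S,2R,5S)-menthyloxy]dihydrofuran-2(3H)-one | O=C1[C@@H]([C@@H](O)c2ccc(OCC=C(C)C)c(OC)c2)[C@H](C2(c3ccc(O[Si](C(C)C)(C(C)C)C(C)C)c(OC)c3)SCCCS2)[C@@H](O[C@H]2C[C@@H](C)CC[C@@H]2C(C)C)O1 | intermediate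
16 | (3R,4S,5S)-3-[(R)-hydroxy{3-methoxy-4-(3-methylbut-2-enyloxy)phenyl}methyl]-4-[3-methoxy-4-(triisopropylsilyloxy)benzoyl]-5-[(1S,2R,5S)-menthyloxy]dihydrofuran-2(3H)-one | O=C1[C@@H]([C@@H](O)c2ccc(OCC=C(C)C)c(OC)c2)[C@H](C(=O)c2ccc(O[Si](C(C)C)(C(C)C)C(C)C)c(OC)c2)[C@@H](O[C@H]2C[C@@H](C)CC[C@@H]2C(C)C)O1 | intermediate
17 | (1R,2S,3S)-2,3-bis(hydroxymethyl)-1-[3-methoxy-4-(3-methylbut-2-enyloxy)phenyl]-4-[3-methoxy-4-(triisopropylsilyloxy)phenyl]butane-1,4-diol, epimer mixture at C4 (lignan C7) | OC[C@@H]([C@@H](O)c1ccc(OCC=C(C)C)c(OC)c1)[C@H](C(O)c1ccc(O[Si](C(C)C)(C(C)C)C(C)C)c(OC)c1)CO | intermediate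
18 | (2R,3S,4S)-3-(hydroxymethyl)-4-{hydroxy[3-methoxy-4-(triisopropylsilyloxy)phenyl]methyl}-2-[3-methoxy-4-(3-methylbut-2-enyloxy)phenyl]tetrahydrofuran, carbinol epimer mixture | OC[C@@H]1[C@H](C(O)c2ccc(O[Si](C(C)C)(C(C)C)C(C)C)c(OC)c2)CO[C@H]1c3ccc(OCC=C(C)C)c(OC)c3 | intermediate
19 | triisopropyl{2-methoxy-4-[(1R,3aS,4R,6aS)-4-[3-methoxy-4-(3-methylbut-2-enyloxy)phenyl]tetrahydro-1H,3H-furo[3,4-c]furan-1-yl]phenoxy}silane | COc1cc([C@@H]2OC[C@@H]3[C@H]2CO[C@H]3c2ccc(OCC=C(C)C)c(OC)c2)ccc1O[Si](C(C)C)(C(C)C)C(C)C | intermediate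
20 | 4-[(1R,3aS,4R,6aS)-4-[3-methoxy-4-(3-methylbut-2-enyloxy)phenyl]tetrahydro-1H,3H-furo[3,4-c]furan-1-yl]-2-methoxyphenol, (7R,7'R,8S,8'S) | COc1cc([C@@H]2OC[C@@H]3[C@H]2CO[C@H]3c2ccc(OCC=C(C)C)c(OC)c2)ccc1O | target

**Step count**

Total: 10 steps. Longest linear sequence: 7 steps (1, 2, 6, 7, 8, 9, 10; the vanillin branch 3, 4, 6–10 is equally long).

**Steps most likely to fail**

1. Step 6. What may go wrong: carbonyl (1,2) attack or proton transfer instead of conjugate addition, incomplete capture of the hindered enolate by the aldehyde, or reversal of the aldol before the quench. Fallback: decouple the two bond formations. It sets out from 10 and 6. Anion 12 is added to 6 alone and the enolate is protonated cold with AcOH, so that the trans Michael adduct (4S,5S)-4-{2-[3-methoxy-4-(triisopropylsilyloxy)phenyl]-1,3-dithian-2-yl}-5-menthyloxydihydrofuran-2(3H)-one F1 is isolated and purified. In a separate operation F1 is deprotonated with LiN(i-Pr)2 (THF, −78 °C) to regenerate enolate 13 free of excess anion and unreacted butenolide, aldehyde 11 is added, and a cold AcOH quench of 14 returns the route at 15. The dithianyl group on C8 again directs the aldehyde to the opposite face.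

2. Step 9. What may go wrong: acid-promoted ionisation of the aryl prenyl ether (loss or C-migration of the prenyl group) competing with ionisation of the carbinols, re-ionisation of the product leading to endo-aryl epimers, or capture of one benzylic cation by the other benzylic hydroxyl. Fallback: carry an acid-robust allyl ether through the cyclisation and create the prenyl group last. It sets out from 7 (with 6 and 10) and returns at 19.
   - Vanillin 7 is allylated (allyl bromide, K2CO3, DMF) to 4-allyloxy-3-methoxybenzaldehyde F4.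
   - F4 replaces 11 in the step-6 protocol to give the allyl aldol adduct F5.
   - MeI/CaCO3 hydrolysis gives the allyl keto lactone F6.
   - LiAlH4 gives the allyl tetraol F7.
   - Cyclisation gives the allyl furofuran silyl ether F8; acid strength and temperature can now be chosen freely (CSA at rt or BF3·OEt2 at −78 °C).
   - Olefin cross-metathesis of F8 with excess 2-methylbut-2-ene, using the second-generation Grubbs catalyst (H2IMes)(PCy3)Cl2Ru=CHPh in CH2Cl2 at 40 °C, converts the allyl ether into the prenyl ether 19.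

3. Step 7. What may go wrong: slow S-alkylation of the fully substituted dithiane, with retro-aldol cleavage or E1cB opening of the β-acyloxy ketone on prolonged heating. Fallback: reduce first and unmask later. It sets out from 15 and returns at 17.
   - LiAlH4 (THF, 0 °C → rt) reduces lactone and acetal with the dithiane intact, giving the dithiane triol F2.
   - MeI/CaCO3 in aqueous MeCN then unmasks the ketone on a substrate without lactone, acetal or β-leaving group, giving the trihydroxy ketone F3 (expected to rest largely as a cyclic hemiketal).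
   - F3 is reduced without delay (NaBH4, MeOH, 0 °C) to tetraol 17.

**Further compounds**

F1 | step 6 | (4S,5S)-4-{2-[3-methoxy-4-(triisopropylsilyloxy)phenyl]-1,3-dithian-2-yl}-5-[(1S,2R,5S)-menthyloxy]dihydrofuran-2(3H)-one | O=C1C[C@H](C2(c3ccc(O[Si](C(C)C)(C(C)C)C(C)C)c(OC)c3)SCCCS2)[C@@H](O[C@H]2C[C@@H](C)CC[C@@H]2C(C)C)O1
F2 | step 7 | (1R,2S,3S)-2-(hydroxymethyl)-1-[3-methoxy-4-(3-methylbut-2-enyloxy)phenyl]-3-{2-[3-methoxy-4-(triisopropylsilyloxy)phenyl]-1,3-dithian-2-yl}butane-1,4-diol | OC[C@@H]([C@@H](O)c1ccc(OCC=C(C)C)c(OC)c1)[C@H](C1(c2ccc(O[Si](C(C)C)(C(C)C)C(C)C)c(OC)c2)SCCCS1)CO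
F3 | step 7 | (2S,3S,4R)-4-hydroxy-2,3-bis(hydroxymethyl)-4-[3-methoxy-4-(3-methylbut-2-enyloxy)phenyl]-1-[3-methoxy-4-(triisopropylsilyloxy)phenyl]butan-1-one | OC[C@@H]([C@@H](O)c1ccc(OCC=C(C)C)c(OC)c1)[C@H](C(=O)c1ccc(O[Si](C(C)C)(C(C)C)C(C)C)c(OC)c1)CO
F4 | step 9 | 4-allyloxy-3-methoxybenzaldehyde | COc1cc(C=O)ccc1OCC=C
F5 | step 9 | (3R,4S,5S)-3-[(R)-(4-allyloxy-3-methoxyphenyl)(hydroxy)methyl]-4-{2-[3-methoxy-4-(triisopropylsilyloxy)phenyl]-1,3-dithian-2-yl}-5-[(1S,2R,5S)-menthyloxy]dihydrofuran-2(3H)-one | O=C1[C@@H]([C@@H](O)c2ccc(OCC=C)c(OC)c2)[C@H](C2(c3ccc(O[Si](C(C)C)(C(C)C)C(C)C)c(OC)c3)SCCCS2)[C@@H](O[C@H]2C[C@@H](C)CC[C@@H]2C(C)C)O1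
F6 | step 9 | (3R,4S,5S)-3-[(R)-(4-allyloxy-3-methoxyphenyl)(hydroxy)methyl]-4-[3-methoxy-4-(triisopropylsilyloxy)benzoyl]-5-[(1S,2R,5S)-menthyloxy]dihydrofuran-2(3H)-one | O=C1[C@@H]([C@@H](O)c2ccc(OCC=C)c(OC)c2)[C@H](C(=O)c2ccc(O[Si](C(C)C)(C(C)C)C(C)C)c(OC)c2)[C@@H](O[C@H]2C[C@@H](C)CC[C@@H]2C(C)C)O1
F7 | step 9 | (1R,2S,3S)-1-(4-allyloxy-3-methoxyphenyl)-2,3-bis(hydroxymethyl)-4-[3-methoxy-4-(triisopropylsilyloxy)phenyl]butane-1,4-diol, epimer mixture at C4 | OC[C@@H]([C@@H](O)c1ccc(OCC=C)c(OC)c1)[C@H](C(O)c1ccc(O[Si](C(C)C)(C(C)C)C(C)C)c(OC)c1)CO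
F8 | step 9 | {4-[(1R,3aS,4R,6aS)-4-(4-allyloxy-3-methoxyphenyl)tetrahydro-1H,3H-furo[3,4-c]furan-1-yl]-2-methoxyphenoxy}triisopropylsilane | COc1cc([C@@H]2OC[C@@H]3[C@H]2CO[C@H]3c2ccc(OCC=C)c(OC)c2)ccc1O[Si](C(C)C)(C(C)C)C(C)C
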